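**Retrosynthetic overview**
- Ring C is opened at O1–C2: an enantioselective oxa-Michael closure of a tert-butyl-ester-activated 2'-hydroxychalcone (16), made from the ring A β-ketoester 15 and the benzodioxane aldehyde 12, sets C2; the ester is then lost by decarboxylation.
- Ring D is opened at O4'–C7''. C7'' is benzylic to the para-oxygenated guaiacyl ring E, so this bond ionises reversibly to a quinone methide type cation. Only C8'' (bearing the C9'' hydroxymethyl, bound to O3') has to be preset.
- C8'' is set by an auxiliary-controlled syn-aldol of an N-(aryloxyacetyl)oxazolidinone with O-benzylvanillin. The O3'–C8'' ether is made beforehand by alkylating the 3-OH of 4-O-allyl-protected 3,4-dihydroxybenzaldehyde acetal. The C7'' configuration that the aldol also creates is immaterial, because the closure passes through the cation.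
- Order of ring formation: rings A, B and E are bought; ring D is closed in step 8, ring C in step 12; debenzylation is last.

Key step: step 8

Assumption: the epi-quinidine-derived amine–thiourea is taken to deliver the 2S flavanone in step 12; should a model alkylidene show the opposite sense, the quinine-derived pseudoenantiomer is used instead.

**Route**

Step 1
Reactants: 1 3,4-dihydroxybenzaldehyde
Product: 2 4-(allyloxy)-3-hydroxybenzaldehyde
Conditions: allyl bromide (1.05 equiv), NaHCO3, NaI (cat.), DMF, 40 °C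
Reagents that add atoms: allyl bromide, C=CCBr
Why: Regioselective Williamson etherification: the 4-OH para to the formyl group is the more acidic phenol, so with the weak base only its phenoxide should form and be allylated, leaving the 3-OH (the later O3') free.

Step 2
Reactants: 2 4-(allyloxy)-3-hydroxybenzaldehyde
Product: 3 2-(allyloxy)-5-(1,3-dioxolan-2-yl)phenol
Conditions: ethylene glycol (3 equiv), TsOH·H2O (cat.), toluene, reflux, Dean–Stark; Et3N quench
Reagents that add atoms: ethylene glycol, OCCO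
Why: Acid-catalysed acetalisation with azeotropic removal of water masks the aldehyde against the enolate, hydride and Pd steps that follow; the allyl ether and phenol are inert.

Step 3
Reactants: 4 (S)-4-benzyloxazolidin-2-one
Product: 5 (S)-4-benzyl-3-(bromoacetyl)oxazolidin-2-one
Conditions: n-BuLi (1.05 equiv), THF, −78 °C; bromoacetyl bromide, −78 → 0 °C
Reagents that add atoms: bromoacetyl bromide, BrCC(Br)=O
Why: N-acylation of the lithiated oxazolidinone, in which acyl substitution at the acid bromide is much faster at −78 °C than SN2 displacement at CH2Br.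

Step 4
Reactants: 3 2-(allyloxy)-5-(1,3-dioxolan-2-yl)phenol; 5 (S)-4-benzyl-3-(bromoacetyl)oxazolidin-2-one
Product: 6 (S)-3-{[2-(allyloxy)-5-(1,3-dioxolan-2-yl)phenoxy]acetyl}-4-benzyloxazolidin-2-one
Conditions: K2CO3 (1.5 equiv), acetone, rt
Reagents that add atoms: none
Why: Williamson etherification of the only free phenol with the activated α-bromo imide should form the O3'–C8'' bond, with the regiochemistry fixed in step 1.

Step 5
Reactants: 6 (S)-3-{[2-(allyloxy)-5-(1,3-dioxolan-2-yl)phenoxy]acetyl}-4-benzyloxazolidin-2-one; 7 4-(benzyloxy)-3-methoxybenzaldehyde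
Product: 8 (S)-3-[(2S,3R)-2-[2-(allyloxy)-5-(1,3-dioxolan-2-yl)phenoxy]-3-[4-(benzyloxy)-3-methoxyphenyl]-3-hydroxypropanoyl]-4-benzyloxazolidin-2-one
Conditions: Et3N (1.4 equiv), Bu2BOTf (1.2 equiv), CH2Cl2, −78 → 0 °C; then 7, −78 → 0 °C; pH 7 buffer, MeOH, 30% H2O2, 0 °C
Reagents that add atoms: none
Why: Evans syn-aldol of a glycolate-type imide: the Z-boron enolate reacts through a Zimmerman–Traxler chair on the face opposite the auxiliary benzyl group, which sets C8'' (2S in the imide, 8''R once C1 is reduced) and, without consequence, C7'' (R); the amine-buffered low temperature should spare the aryl dioxolane.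

Step 6
Reactants: 8 syn-aldol imide
Product: 9 (1R,2R)-2-[2-(allyloxy)-5-(1,3-dioxolan-2-yl)phenoxy]-1-[4-(benzyloxy)-3-methoxyphenyl]propane-1,3-diol
Conditions: NaBH4 (4 equiv), THF/H2O (4:1), 0 °C → rt
Reagents that add atoms: none
Why: Reductive cleavage of the N-acyloxazolidinone gives the C9'' primary alcohol and returns the auxiliary; run promptly at 0 °C it should not epimerise C8'', which then no longer lies next to a carbonyl group.

Step 7
Reactants: 9 allyl- and acetal-protected diol
Product: 11 3-{[(1R,2R)-1-[4-(benzyloxy)-3-methoxyphenyl]-1,3-dihydroxypropan-2-yl]oxy}-4-hydroxybenzaldehyde, via (1R,2R)-1-[4-(benzyloxy)-3-methoxyphenyl]-2-[5-(1,3-dioxolan-2-yl)-2-hydroxyphenoxy]propane-1,3-diol 10 (not isolated)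
Conditions: Pd(PPh3)4 (5 mol%), morpholine (5 equiv), THF, rt; then 1 M aq HCl to pH ≈ 1, 0 °C → rt, 30 min
Reagents that add atoms: water, O
Why: Tsuji–Trost deallylation (allyl transfer to morpholine) frees the C4' phenol under neutral conditions while the aldehyde is still masked, and brief dilute aqueous acid then hydrolyses the electron-rich aryl dioxolane much faster than it ionises C7'' (any ring D formed early is simply product 12).

Step 8
Reactants: 11 C8''-defined arylglycerol aryl ether (key-step precursor)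
Product: 12 (2R,3R)-2-[4-(benzyloxy)-3-methoxyphenyl]-3-(hydroxymethyl)-2,3-dihydro-1,4-benzodioxine-6-carbaldehyde (trans)
Conditions: TsOH·H2O (0.2 equiv), toluene/1,4-dioxane (9:1), 0.02 M, 80 °C, until no cis isomer remains
Reagents that add atoms: none
Why: TsOH protonates the C7'' carbinol, which loses water to a planar benzylic cation delocalised onto the para-benzyloxy oxygen of ring E (a quinone methide type oxocarbenium ion), and the free C4' phenol adds to C7'' in a 6-exo-trig closure of ring D, forming O4'–C7''. The closest known reaction is the acid-mediated cyclisation of arylglycerol β-aryl ethers to trans-2-aryl-3-hydroxymethyl-1,4-benzodioxanes used for benzodioxane neolignans. The new C7'' centre is under thermodynamic control: the benzylic aryl ether re-ionises under the same acid (the 4-formylphenol is a good leaving group), so any cis isomer reopens and the diequatorial trans (7''R,8''R) ring should accumulate whatever the C7'' configuration of 11 or of any anti-aldol material carried along. C8'' lies outside the ionising system and keeps its R configuration, provided that capture by the neighbouring phenol outruns loss of the C8'' proton to an enol ether; the intramolecular six-membered trap, moderate temperature and high dilution favour this. Chemoselectivity between the two carbinols is built in, because only the benzylic C7''–OH can ionise and the primary C9''–OH (which could otherwise close an isomeric dioxane) stays untouched.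

Step 9
Reactants: 13 2,4,6-trihydroxyacetophenone
Product: 14 1-[2,4-bis(benzyloxy)-6-hydroxyphenyl]ethanone
Conditions: BnBr (2.1 equiv), K2CO3 (2.2 equiv), DMF, rt
Reagents that add atoms: benzyl bromide, BrCc1ccccc1
Why: Williamson etherification in which the hydroxyl hydrogen-bonded to the acetyl carbonyl is the least reactive, so two equivalents of benzyl bromide should go to the other two phenols.

Step 10
Reactants: 14 1-[2,4-bis(benzyloxy)-6-hydroxyphenyl]ethanone
Product: 15 tert-butyl 3-[2,4-bis(benzyloxy)-6-hydroxyphenyl]-3-oxopropanoate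
Conditions: LiHMDS (3.3 equiv), THF, −78 °C; Boc2O (1.1 equiv), −78 → 0 °C; AcOH quench
Reagents that add atoms: di-tert-butyl dicarbonate, CC(C)(C)OC(=O)OC(=O)OC(C)(C)C
Why: Crossed Claisen-type C-acylation of the lithium phenoxide–enolate dianion; the third equivalent of base keeps the product as its enolate, and any aryl carbonate formed at the phenoxide oxygen should be passed on to the adjacent enolate carbon.

Step 11
Reactants: 12 trans-benzodioxane aldehyde; 15 tert-butyl β-ketoester
Product: 16 tert-butyl 2-[2,4-bis(benzyloxy)-6-hydroxybenzoyl]-3-{(2R,3R)-2-[4-(benzyloxy)-3-methoxyphenyl]-3-(hydroxymethyl)-2,3-dihydro-1,4-benzodioxin-6-yl}prop-2-enoate (alkene isomers, used as the mixture)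
Conditions: piperidine (20 mol%), AcOH (20 mol%), toluene, 4 Å MS, rt → 40 °C
Reagents that add atoms: none
Why: Knoevenagel condensation of the doubly activated methylene with the non-enolisable aldehyde gives the ester-activated chalcone; the ketone-chelated phenol should not cyclise without bifunctional catalysis, and the free C9'' alcohol and ring D are inert to the amine/acid buffer.

Step 12
Reactants: 16 alkylidene β-ketoester
Product: 19 (2S)-5,7-bis(benzyloxy)-2-{(2R,3R)-2-[4-(benzyloxy)-3-methoxyphenyl]-3-(hydroxymethyl)-2,3-dihydro-1,4-benzodioxin-6-yl}chroman-4-one, via tert-butyl (2S)-5,7-bis(benzyloxy)-2-{(2R,3R)-2-[4-(benzyloxy)-3-methoxyphenyl]-3-(hydroxymethyl)-2,3-dihydro-1,4-benzodioxin-6-yl}-4-oxochromane-3-carboxylate 17 (not isolated), via the corresponding (2S)-4-oxochromane-3-carboxylic acid 18 (not isolated)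
Conditions: 9-amino-9-deoxy-epi-quinidine 3,5-bis(trifluoromethyl)phenyl thiourea (10 mol%), toluene, −25 °C; then TsOH·H2O (0.5 equiv), 80 °C
Reagents that add atoms: none
Why: Bifunctional amine–thiourea-catalysed enantioselective 6-endo-trig oxa-Michael addition, in which the thiourea binds the β-ketoester and the quinuclidine delivers the phenol to one face of the alkylidene so that the catalyst sets C2 (S); acid then cleaves the tert-butyl ester and the β-keto acid decarboxylates, which removes the C3 centre, while the acid can only return ring D to its trans form.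

Step 13
Reactants: 19 tri-O-benzylsilandrin
Product: 20 silandrin
Conditions: H2 (1 atm), 10% Pd/C, EtOAc/MeOH (1:1), rt, stopped at full debenzylation
Reagents that add atoms: none
Why: Catalytic hydrogenolysis of the three aryl benzyl ethers is neutral, so C2 is not exposed to the base-induced ring opening that racemises flavanones, and primary benzyl aryl ethers should cleave well before the hindered secondary benzylic C–O bonds at C2 and C7''.

**Compound list**

1 | 3,4-dihydroxybenzaldehyde | O=Cc1ccc(O)c(O)c1 | starting material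
2 | 4-(allyloxy)-3-hydroxybenzaldehyde | O=Cc1ccc(OCC=C)c(O)c1 | intermediate
3 | 2-(allyloxy)-5-(1,3-dioxolan-2-yl)phenol | Oc1cc(C2OCCO2)ccc1OCC=C | intermediate
4 | (S)-4-benzyloxazolidin-2-one | O=C1N[C@@H](Cc2ccccc2)CO1 | starting material
5 | (S)-4-benzyl-3-(bromoacetyl)oxazolidin-2-one | O=C(CBr)N1[C@@H](Cc2ccccc2)COC1=O | intermediate
6 | (S)-3-{[2-(allyloxy)-5-(1,3-dioxolan-2-yl)phenoxy]acetyl}-4-benzyloxazolidin-2-one | O=C(COc1cc(C2OCCO2)ccc1OCC=C)N1[C@@H](Cc2ccccc2)COC1=O | intermediate
7 | 4-(benzyloxy)-3-methoxybenzaldehyde | COc1cc(C=O)ccc1OCc1ccccc1 | starting material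
8 | (S)-3-[(2S,3R)-2-[2-(allyloxy)-5-(1,3-dioxolan-2-yl)phenoxy]-3-[4-(benzyloxy)-3-methoxyphenyl]-3-hydroxypropanoyl]-4-benzyloxazolidin-2-one | COc1cc([C@@H](O)[C@H](Oc2cc(C3OCCO3)ccc2OCC=C)C(=O)N2[C@@H](Cc3ccccc3)COC2=O)ccc1OCc1ccccc1 | intermediate
9 | (1R,2R)-2-[2-(allyloxy)-5-(1,3-dioxolan-2-yl)phenoxy]-1-[4-(benzyloxy)-3-methoxyphenyl]propane-1,3-diol | COc1cc([C@@H](O)[C@@H](CO)Oc2cc(C3OCCO3)ccc2OCC=C)ccc1OCc1ccccc1 | intermediate
10 | (1R,2R)-1-[4-(benzyloxy)-3-methoxyphenyl]-2-[5-(1,3-dioxolan-2-yl)-2-hydroxyphenoxy]propane-1,3-diol | COc1cc([C@@H](O)[C@@H](CO)Oc2cc(C3OCCO3)ccc2O)ccc1OCc1ccccc1 | intermediate (not isolated)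
11 | 3-{[(1R,2R)-1-[4-(benzyloxy)-3-methoxyphenyl]-1,3-dihydroxypropan-2-yl]oxy}-4-hydroxybenzaldehyde | COc1cc([C@@H](O)[C@@H](CO)Oc2cc(C=O)ccc2O)ccc1OCc1ccccc1 | intermediate (key-step precursor)
12 | (2R,3R)-2-[4-(benzyloxy)-3-methoxyphenyl]-3-(hydroxymethyl)-2,3-dihydro-1,4-benzodioxine-6-carbaldehyde | COc1cc([C@H]2Oc3ccc(C=O)cc3O[C@@H]2CO)ccc1OCc1ccccc1 | intermediate (key-step product)
13 | 2,4,6-trihydroxyacetophenone | CC(=O)c1c(O)cc(O)cc1O | starting material
14 | 1-[2,4-bis(benzyloxy)-6-hydroxyphenyl]ethanone | CC(=O)c1c(O)cc(OCc2ccccc2)cc1OCc1ccccc1 | intermediate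
15 | tert-butyl 3-[2,4-bis(benzyloxy)-6-hydroxyphenyl]-3-oxopropanoate | CC(C)(C)OC(=O)CC(=O)c1c(O)cc(OCc2ccccc2)cc1OCc1ccccc1 | intermediate
16 | tert-butyl 2-[2,4-bis(benzyloxy)-6-hydroxybenzoyl]-3-{(2R,3R)-2-[4-(benzyloxy)-3-methoxyphenyl]-3-(hydroxymethyl)-2,3-dihydro-1,4-benzodioxin-6-yl}prop-2-enoate (alkene isomer mixture) | COc1cc([C@H]2Oc3ccc(C=C(C(=O)OC(C)(C)C)C(=O)c4c(O)cc(OCc5ccccc5)cc4OCc4ccccc4)cc3O[C@@H]2CO)ccc1OCc1ccccc1 | intermediate
17 | tert-butyl (2S)-5,7-bis(benzyloxy)-2-{(2R,3R)-2-[4-(benzyloxy)-3-methoxyphenyl]-3-(hydroxymethyl)-2,3-dihydro-1,4-benzodioxin-6-yl}-4-oxochromane-3-carboxylate (C3 epimers/enol) | COc1cc([C@H]2Oc3ccc([C@@H]4C(C(=O)OC(C)(C)C)C(=O)c5c(OCc6ccccc6)cc(OCc6ccccc6)cc5O4)cc3O[C@@H]2CO)ccc1OCc1ccccc1 | intermediate (not isolated)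
18 | (2S)-5,7-bis(benzyloxy)-2-{(2R,3R)-2-[4-(benzyloxy)-3-methoxyphenyl]-3-(hydroxymethyl)-2,3-dihydro-1,4-benzodioxin-6-yl}-4-oxochromane-3-carboxylic acid | COc1cc([C@H]2Oc3ccc([C@@H]4C(C(=O)O)C(=O)c5c(OCc6ccccc6)cc(OCc6ccccc6)cc5O4)cc3O[C@@H]2CO)ccc1OCc1ccccc1 | intermediate (not isolated)
19 | (2S)-5,7-bis(benzyloxy)-2-{(2R,3R)-2-[4-(benzyloxy)-3-methoxyphenyl]-3-(hydroxymethyl)-2,3-dihydro-1,4-benzodioxin-6-yl}chroman-4-one | COc1cc([C@H]2Oc3ccc([C@@H]4CC(=O)c5c(OCc6ccccc6)cc(OCc6ccccc6)cc5O4)cc3O[C@@H]2CO)ccc1OCc1ccccc1 | intermediate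
20 | silandrin, (2S)-5,7-dihydroxy-2-{(2R,3R)-2-(4-hydroxy-3-methoxyphenyl)-3-(hydroxymethyl)-2,3-dihydro-1,4-benzodioxin-6-yl}chroman-4-one | COc1cc([C@H]2Oc3ccc([C@@H]4CC(=O)c5c(O)cc(O)cc5O4)cc3O[C@@H]2CO)ccc1O | target

**Step count**

Total: 13 steps. Longest linear sequence: 10 steps (1, 2, 4, 5, 6, 7, 8, 11, 12, 13) from 3,4-dihydroxybenzaldehyde.

**Steps most likely to fail**

Step 8 (key step). The ionisation may be diverted: the cation may lose the C8'' proton to an enol ether (which would also erase C8''), alkylate ring E of a second molecule, or the cis ring may not fully re-open and equilibrate to trans. The fallback changes the electrophile from the O-benzyl oxocarbenium ion to a neutral para-quinone methide, which needs a free ring E phenol and forms under much milder conditions. It sets out from imide 6. The same boron aldol with commercial 4-(tert-butyldimethylsilyloxy)-3-methoxybenzaldehyde should give the syn adduct (S)-3-[(2S,3R)-2-[2-(allyloxy)-5-(1,3-dioxolan-2-yl)phenoxy]-3-[4-(tert-butyldimethylsilyloxy)-3-methoxyphenyl]-3-hydroxypropanoyl]-4-benzyloxazolidin-2-one F1. LiBH4 (THF, MeOH, 0 °C) should then give the diol (1R,2R)-2-[2-(allyloxy)-5-(1,3-dioxolan-2-yl)phenoxy]-1-[4-(tert-butyldimethylsilyloxy)-3-methoxyphenyl]propane-1,3-diol F2. Pd(PPh3)4 with K2CO3 in MeOH removes the allyl and the aryl silyl group in one operation, to the bisphenol (1R,2R)-2-[5-(1,3-dioxolan-2-yl)-2-hydroxyphenoxy]-1-(4-hydroxy-3-methoxyphenyl)propane-1,3-diol F3. Catalytic TsOH in wet THF at room temperature hydrolyses the acetal and dehydrates the para-hydroxybenzylic alcohol to the quinone methide, which the C4' phenol traps to give (2R,3R)-2-(4-hydroxy-3-methoxyphenyl)-3-(hydroxymethyl)-2,3-dihydro-1,4-benzodioxine-6-carbaldehyde F4. A cis fraction would be equilibrated through the same quinone methide with K2CO3 in DMF. Benzylation of the ring E phenol (BnBr, K2CO3, acetone) brings the route back to 12.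

Step 12. Facial selectivity in the oxa-Michael addition may be poor, uncatalysed closure may already have occurred in step 11, or C2 may erode by retro-oxa-Michael opening during the hot acid decarboxylation. The fallback gives up enantioselective ring closure for a kinetic resolution, and it also bypasses steps 10 and 11. It sets out from aldehyde 12 and acetophenone 14. Claisen–Schmidt condensation (KOH, EtOH, rt) should give the chalcone (E)-1-[2,4-bis(benzyloxy)-6-hydroxyphenyl]-3-{(2R,3R)-2-[4-(benzyloxy)-3-methoxyphenyl]-3-(hydroxymethyl)-2,3-dihydro-1,4-benzodioxin-6-yl}prop-2-en-1-one F5. NaOAc in refluxing EtOH closes ring C without control, to 19 together with its C2 epimer, the (2R)-chroman-4-one F6. Asymmetric transfer hydrogenation under kinetic resolution (RuCl(p-cymene)(TsDPEN), HCO2H/Et3N, rt; catalyst enantiomer chosen on racemic 5,7-bis(benzyloxy)flavanone so that the 2R series is consumed) should reduce F6 to the cis (2R,4R)-chroman-4-ol F7. This is separated by chromatography from unreacted 19, where the route is rejoined.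

Step 10. The acylation may go to oxygen (enol or aryl carbonate) instead of carbon, or the product phenoxide may attack the tert-butyl ester and lactonise to a 4-hydroxycoumarin. The fallback replaces the intermolecular C-acylation of a dianion by a deliberate O-acylation followed by intramolecular acyl transfer. It sets out from 14. Boc2O with catalytic DMAP and Et3N in CH2Cl2 should give 2-acetyl-3,5-bis(benzyloxy)phenyl tert-butyl carbonate F8. LiHMDS (2.2 equiv, THF, −78 → −20 °C) then moves the tert-butoxycarbonyl group from the phenol oxygen to the enolate carbon through a six-membered transition state (Baker–Venkataraman type rearrangement), with the phenoxide as leaving group, and returns to 15.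

Further compounds
F1 | step 8 | (S)-3-[(2S,3R)-2-[2-(allyloxy)-5-(1,3-dioxolan-2-yl)phenoxy]-3-[4-(tert-butyldimethylsilyloxy)-3-methoxyphenyl]-3-hydroxypropanoyl]-4-benzyloxazolidin-2-one | COc1cc([C@@H](O)[C@H](Oc2cc(C3OCCO3)ccc2OCC=C)C(=O)N2[C@@H](Cc3ccccc3)COC2=O)ccc1O[Si](C)(C)C(C)(C)C
F2 | step 8 | (1R,2R)-2-[2-(allyloxy)-5-(1,3-dioxolan-2-yl)phenoxy]-1-[4-(tert-butyldimethylsilyloxy)-3-methoxyphenyl]propane-1,3-diol | COc1cc([C@@H](O)[C@@H](CO)Oc2cc(C3OCCO3)ccc2OCC=C)ccc1O[Si](C)(C)C(C)(C)C
F3 | step 8 | (1R,2R)-2-[5-(1,3-dioxolan-2-yl)-2-hydroxyphenoxy]-1-(4-hydroxy-3-methoxyphenyl)propane-1,3-diol | COc1cc([C@@H](O)[C@@H](CO)Oc2cc(C3OCCO3)ccc2O)ccc1O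
F4 | step 8 | (2R,3R)-2-(4-hydroxy-3-methoxyphenyl)-3-(hydroxymethyl)-2,3-dihydro-1,4-benzodioxine-6-carbaldehyde | COc1cc([C@H]2Oc3ccc(C=O)cc3O[C@@H]2CO)ccc1O
F5 | step 12 | (E)-1-[2,4-bis(benzyloxy)-6-hydroxyphenyl]-3-{(2R,3R)-2-[4-(benzyloxy)-3-methoxyphenyl]-3-(hydroxymethyl)-2,3-dihydro-1,4-benzodioxin-6-yl}prop-2-en-1-one | COc1cc([C@H]2Oc3ccc(/C=C/C(=O)c4c(O)cc(OCc5ccccc5)cc4OCc4ccccc4)cc3O[C@@H]2CO)ccc1OCc1ccccc1
F6 | step 12 | (2R)-5,7-bis(benzyloxy)-2-{(2R,3R)-2-[4-(benzyloxy)-3-methoxyphenyl]-3-(hydroxymethyl)-2,3-dihydro-1,4-benzodioxin-6-yl}chroman-4-one | COc1cc([C@H]2Oc3ccc([C@H]4CC(=O)c5c(OCc6ccccc6)cc(OCc6ccccc6)cc5O4)cc3O[C@@H]2CO)ccc1OCc1ccccc1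
F7 | step 12 | (2R,4R)-5,7-bis(benzyloxy)-2-{(2R,3R)-2-[4-(benzyloxy)-3-methoxyphenyl]-3-(hydroxymethyl)-2,3-dihydro-1,4-benzodioxin-6-yl}chroman-4-ol | COc1cc([C@H]2Oc3ccc([C@H]4C[C@@H](O)c5c(OCc6ccccc6)cc(OCc6ccccc6)cc5O4)cc3O[C@@H]2CO)ccc1OCc1ccccc1
F8 | step 10 | 2-acetyl-3,5-bis(benzyloxy)phenyl tert-butyl carbonate | CC(=O)c1c(OC(=O)OC(C)(C)C)cc(OCc2ccccc2)cc1OCc1ccccc1
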